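A small charge of Q, 0.060 M in the north-west run, gave me an odd pair of numbers. J peaked in the readings at 21%, yet L ended at 67%, more than that peak. L also rose after J did. I read J in that run as a stock that is renewed while it drains, so that a small stock passed a large flow.

| flask | Q | E | remark | time |
|---|---|---|---|---|
| north-west | 0.060 M | 0.144 M | run made earlier |  |
| north | 0.24 M | 0.144 M | run made earlier |  |
| east | 0.12 M | 0.072 M | run made earlier |  |
| flask | 0.12 M | 0.144 M |  | 15 d |

- north-west (time / d: J / %, L / %, Q / %): 0.167: 11, 1, 90; 0.333: 18, 3, 77; 0.833: 21, 16, 55; 1.67: 17, 34, 36; 4.00: 6, 63, 14; 10.0: 0, 67, 0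
- north (time / d: J / %, L / %, Q / %): 0.167: 12, 0, 82; 0.333: 15, 0, 74; 0.833: 16, 14, 65; 1.67: 11, 25, 56; 4.00: 2, 39, 47; 10.0: 0, 45, 42
- east (time / d: J / %, L / %, Q / %): 0.167: 4, 1, 92; 0.417: 9, 3, 84; 1.25: 8, 17, 73; 3.00: 3, 28, 57; 10.0: 0, 42, 42

(scatter of a reading: 2 percentage points)



- time, not beyond 15 d, at which the flask holds most J
- the amount of J, in percent of the Q charged, at that time

So I counted turnovers. Between 0.833 d and 1.67 d of that run, L rose by 18 percentage points over a mean J of 19.0%. The last reading of that run put the share of the Q that went to L at 67%. The turnover rate λ, the share of standing J that leaves per day, therefore read 1.69 /d.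

The first fall of Q in that run read as a rate constant k of 5.45 /M/d, with cE held at its charge. For the flask I held cE at its charge, a pseudo-first-order view, so Q fell at a = k·cE = 0.785 /d. In that view J in the flask peaks where a·Q equals λ·J, which gave me 23.9% at 0.848 d. The flask held 1.20 equivalents of E, and cE falls as Q reacts, so I took that amount as high.

The forecast, reasoning that “J peaks where feed equals 1.6·J”, said 20% at 0.8 d, less J than my figure. The flask gave 20.1% at 0.644 d.

    J → L (k = 8.10 × 10⁻⁴ /min)
    J → D (k = 3.10 × 10⁻⁴ /min)
    Q + E ⇌ J (K = 12.0 /M, k = 0.00460 /M/min)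

At that peak the flask held Q 64.6%, E 70.5% and J 20.1%. With these simulated amounts, k·cE·Q over λ·J came to 1.05. A neighbour flask was charged with 0.36 M of E, which is 3.00 equiv. For that flask I reckoned a as 1.96 /d, and the same reckoning gave 39.5% at 0.549 d. That neighbour flask reached 37.2% of J.

(The runs are calculated with constants of no real substance, and the scatter is random.)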